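**Retrosynthetic overview**
1. Target ⇐ MnO2 oxidation at C7, desilylation and Mitsunobu esterification with inversion at C4 ⇐ 4‑oxo‑7‑hydroxy‑Δ5‑hydroazulene 21 ⇐ SmI2 scission of the C3a–O bond of the oxygen‑bridged cycloadduct 20.
2. Key disconnection: C3a–C8a and C7–C8 by an intramolecular 3‑oxidopyrylium–alkene [5+2] cycloaddition, which closes the cyclopentane and the cycloheptenone together.
3. Enabling feature: the seven‑membered‑ring segment C3a–C4(O)–C5=C6(CH3)–C7(=O), with oxygen on C4 and C7 flanking the C5=C6 bond, is a 3‑oxidopyrylium once an oxygen links C3a and C7. The C8=C8a(CH3) partner hangs on the C1–C2–C3 chain of the five‑membered ring, whose cis C1/C3 oxygens can be tied as a cyclic phenylboronate (temporary ring) that fixes the face.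
4. Pyranone ⇐ Achmatowicz oxidation of furyl carbinol 13 ⇐ 3‑methylfuran + lactol 10; C3 from (R)‑2‑hydroxy‑3‑methylbutanoic acid by dioxolanone alkylation, C1 by Shi epoxidation and epoxide‑to‑allylic‑alcohol isomerisation.
5. Ring order: dioxolanone (auxiliary) → γ‑lactone/lactol → pyranone from the furan → dioxaborinane → five‑ and seven‑membered carbocycles in one step → oxygen bridge cleaved.

Key step: step 9

Remark: C1–C8a are the azulene positions of the target core (C1 acetoxy carbon, C3 tertiary carbinol, C3a/C8a ring fusion, C4 ester carbon, C7 ketone).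
Remark: 13–16 are carried as mixtures at the furfuryl carbon (later C3a) and, for 14–16, at the anomeric carbon; both centres become sp2 in ylide 17 and are written without configuration.

**Step 1**
Reactants: 1 (R)-2-hydroxy-3-methylbutanoic acid; 2 pivalaldehyde
Product: 3 (2R,5R)-2-tert-butyl-5-isopropyl-1,3-dioxolan-4-one
Conditions: p-TsOH (cat.), H2SO4 (cat.), pentane, reflux, water separator; recrystallisation
Reagents that add atoms: none
Why: Acid‑catalysed acetalisation under thermodynamic control should place tert‑butyl and isopropyl cis, so the existing carbinol centre sets the acetal centre.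

**Step 2**
Reactants: 3 (2R,5R)-2-tert-butyl-5-isopropyl-1,3-dioxolan-4-one; 4 prenyl bromide
Product: 6 (2R,5R)-2-tert-butyl-5-isopropyl-5-(3-methylbut-2-en-1-yl)-1,3-dioxolan-4-one, via lithium enolate 5 (not isolated)
Conditions: LiN(iPr)2, THF, −78 °C; then 4, −78 to −30 °C
Reagents that add atoms: none
Why: Dioxolanone enolate alkylation (self‑regeneration of stereocentres): the allylic bromide should enter anti to the tert‑butyl group, so prenyl replaces H with retention and sets the future C3.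

**Step 3**
Reactants: 6 (2R,5R)-2-tert-butyl-5-isopropyl-5-(3-methylbut-2-en-1-yl)-1,3-dioxolan-4-one
Product: 7 (2R,5R)-2-tert-butyl-5-{[(2R)-3,3-dimethyloxiran-2-yl]methyl}-5-isopropyl-1,3-dioxolan-4-one
Conditions: D‑fructose‑derived Shi ketone (0.3 equiv), Oxone (2KHSO5·KHSO4·K2SO4), K2CO3, Bu4NHSO4 (cat.), MeCN/CH2(OMe)2/aq. Na2B4O7 buffer, 0 °C
Reagents that add atoms: potassium peroxymonosulfate (oxidant in Oxone), [K+].[O-]S(=O)(=O)OO
Why: Shi asymmetric epoxidation of the trisubstituted alkene through the spiro dioxirane transition state should give the (R)‑epoxide under catalyst control, which sets the future C1.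

**Step 4**
Reactants: 7 (2R,5R)-2-tert-butyl-5-{[(2R)-3,3-dimethyloxiran-2-yl]methyl}-5-isopropyl-1,3-dioxolan-4-one
Product: 9 (3R,5R)-3-hydroxy-3-isopropyl-5-(prop-1-en-2-yl)dihydrofuran-2(3H)-one, via allylic alcohol 8 (not isolated)
Conditions: Al(OiPr)3, toluene, 110 °C
Reagents that add atoms: none
Why: Aluminium‑alkoxide epoxide‑to‑allylic‑alcohol isomerisation (a methyl hydrogen is lost and the tertiary C–O bond breaks, leaving the C1–O bond and its configuration untouched), after which the C1 alkoxide should translactonise onto the activated dioxolanone carbonyl with loss of pivalaldehyde.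

**Step 5**
Reactants: 9 (3R,5R)-3-hydroxy-3-isopropyl-5-(prop-1-en-2-yl)dihydrofuran-2(3H)-one
Product: 10 (3R,5R)-3-isopropyl-5-(prop-1-en-2-yl)tetrahydrofuran-2,3-diol (anomer mixture)
Conditions: i-Bu2AlH (2.2 equiv), CH2Cl2, −78 °C
Reagents that add atoms: none
Why: Partial reduction of a lactone to the lactol, the tetrahedral aluminium acetal being stable at −78 °C until work‑up; the anomeric centre is of no consequence.

**Step 6**
Reactants: 10 (3R,5R)-3-isopropyl-5-(prop-1-en-2-yl)tetrahydrofuran-2,3-diol; 11 3-methylfuran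
Product: 13 (2R,4R)-2-isopropyl-5-methyl-1-(4-methylfuran-2-yl)hex-5-ene-1,2,4-triol, via 4-methyl-2-furyllithium 12 (not isolated)
Conditions: 11 (3.3 equiv), n-BuLi, TMEDA, THF, −78 to 0 °C; then 10, −78 °C to rt
Reagents that add atoms: none
Why: α‑Lithiation of 3‑methylfuran is expected mainly at C5, remote from the methyl group, and the aryllithium adds to the open hydroxy‑aldehyde form of the lactol (organolithium addition to a lactol); the new carbinol centre forms as a mixture that is erased later and any regioisomeric furan is removed by chromatography.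

**Step 7**
Reactants: 13 (2R,4R)-2-isopropyl-5-methyl-1-(4-methylfuran-2-yl)hex-5-ene-1,2,4-triol
Product: 14 2-[(3R,5R)-3,5-dihydroxy-2,6-dimethylhept-6-en-3-yl]-6-hydroxy-5-methyl-2H-pyran-3(6H)-one
Conditions: NBS (1.05 equiv), NaHCO3, NaOAc, THF/H2O (4:1), 0 °C
Reagents that add atoms: water, O
Why: Achmatowicz rearrangement: the furan, far more nucleophilic than the isopropenyl group, is oxidised to the ene‑dione, which the furfuryl hydroxyl closes to the 6‑hydroxypyranone.

**Step 8**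
Reactants: 14 2-[(3R,5R)-3,5-dihydroxy-2,6-dimethylhept-6-en-3-yl]-6-hydroxy-5-methyl-2H-pyran-3(6H)-one
Product: 16 6-acetoxy-2-[(4R,6R)-4-isopropyl-2-phenyl-6-(prop-1-en-2-yl)-1,3,2-dioxaborinan-4-yl]-5-methyl-2H-pyran-3(6H)-one, via boronate hemiacetal 15 (not isolated)
Conditions: PhB(OH)2, MgSO4, CH2Cl2, rt; then Ac2O, pyridine, DMAP (cat.), 0 °C
Reagents that add atoms: phenylboronic acid, OB(O)c1ccccc1; acetic anhydride, CC(=O)OC(C)=O
Why: Cyclic boronate formation of the 1,3‑diol (as used for prostaglandin 9,11‑diols) leaves the anomeric hydroxyl as the only free OH, which DMAP‑catalysed acylation turns into the ylide precursor.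

**Step 9**
Reactants: 16 6-acetoxy-2-[(4R,6R)-4-isopropyl-2-phenyl-6-(prop-1-en-2-yl)-1,3,2-dioxaborinan-4-yl]-5-methyl-2H-pyran-3(6H)-one
Product: 19 (1R,3R,3aR,7R,8aR)-1,3-dihydroxy-3-isopropyl-6,8a-dimethyl-1,2,3,7,8,8a-hexahydro-4H-3a,7-epoxyazulen-4-one, via oxidopyrylium ylide 17 (not isolated), via boronate cycloadduct 18 (not isolated)
Conditions: iPr2NEt, MeCN (0.01 M), 80 °C; then pinacol, MeOH, rt
Reagents that add atoms: none
Why: Base‑induced loss of acetic acid from 16 gives the 3‑oxidopyrylium 17, whose termini C3a and C7 add suprafacially and in concert across the tethered C8a=C8 bond; the closest known reaction type is the intramolecular oxidopyrylium–alkene [5+2] cycloaddition of 6‑acetoxypyranones. The cyclopentane closes through the C3a–C8a bond over the three‑atom chain (fused mode, chain exo on the new bicycle), and the cycloheptenone closes through C3a–C8a plus C7–C8 as an 8‑oxabicyclo[3.2.1]oct‑3‑en‑2‑one, the only regiochemistry the short tether allows. C3a, C7 and C8a arise together and are fixed relative to one another by the concerted geometry (oxygen bridge syn to C1, angular methyl endo). Their relation to C1 and C3, the facial selectivity the step needs, is secured by the dioxaborinane: bonding requires C3a and C8a as 1,3‑diaxial groups, which builds a 2,4‑dioxa‑3‑borabicyclo[3.2.1]octane in which only the unsubstituted ring oxygen of the ylide, not its oxido‑bearing C4, fits under the O–B–O bridge, so the angular methyl should end anti to both oxygens. High dilution suppresses ylide dimerisation, and transesterification with pinacol then frees the diol.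

**Step 10**
Reactants: 19 (1R,3R,3aR,7R,8aR)-1,3-dihydroxy-3-isopropyl-6,8a-dimethyl-1,2,3,7,8,8a-hexahydro-4H-3a,7-epoxyazulen-4-one
Product: 20 (1R,3R,3aR,7R,8aR)-3-hydroxy-3-isopropyl-6,8a-dimethyl-4-oxo-1,2,3,7,8,8a-hexahydro-4H-3a,7-epoxyazulen-1-yl acetate
Conditions: Ac2O (1.2 equiv), pyridine, DMAP (cat.), CH2Cl2, 0 °C to rt
Reagents that add atoms: acetic anhydride, CC(=O)OC(C)=O
Why: DMAP‑catalysed acylation should take the secondary C1 hydroxyl only, the tertiary C3 hydroxyl next to isopropyl being inert.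

**Step 11**
Reactants: 20 (1R,3R,3aR,7R,8aR)-3-hydroxy-3-isopropyl-6,8a-dimethyl-4-oxo-1,2,3,7,8,8a-hexahydro-4H-3a,7-epoxyazulen-1-yl acetate
Product: 21 (1R,3R,3aS,7R,8aS)-3,7-dihydroxy-3-isopropyl-6,8a-dimethyl-4-oxo-1,2,3,3a,4,7,8,8a-octahydroazulen-1-yl acetate
Conditions: SmI2 (2.5 equiv), THF/MeOH, −78 °C
Reagents that add atoms: none
Why: SmI2 reductive cleavage of an α‑alkoxy ketone (chelated ketyl, loss of the bridging oxygen as the C7 alkoxide) opens the bridge, and MeOH should protonate the C3a samarium enolate from the face anti to the angular methyl and the isopropyl group, which sets the trans ring fusion.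

**Step 12**
Reactants: 21 (1R,3R,3aS,7R,8aS)-3,7-dihydroxy-3-isopropyl-6,8a-dimethyl-4-oxo-1,2,3,3a,4,7,8,8a-octahydroazulen-1-yl acetate
Product: 22 (1R,3R,3aS,7R,8aS)-3-hydroxy-3-isopropyl-6,8a-dimethyl-4-oxo-7-(triethylsilyloxy)-1,2,3,3a,4,7,8,8a-octahydroazulen-1-yl acetate
Conditions: TESCl, imidazole, DMF, 0 °C
Reagents that add atoms: chlorotriethylsilane, CC[Si](Cl)(CC)CC
Why: Silylation of the only secondary alcohol; the tertiary C3 hydroxyl does not react with TESCl/imidazole.

**Step 13**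
Reactants: 22 (1R,3R,3aS,7R,8aS)-3-hydroxy-3-isopropyl-6,8a-dimethyl-4-oxo-7-(triethylsilyloxy)-1,2,3,3a,4,7,8,8a-octahydroazulen-1-yl acetate
Product: 23 (1R,3R,3aR,4S,7R,8aS)-3,4-dihydroxy-3-isopropyl-6,8a-dimethyl-7-(triethylsilyloxy)-1,2,3,3a,4,7,8,8a-octahydroazulen-1-yl acetate
Conditions: NaBH4, CeCl3·7H2O, MeOH, −78 °C
Reagents that add atoms: none
Why: Luche 1,2‑reduction of the enone; hydride is expected on the open face syn to C3a–H and anti to the angular methyl and isopropyl groups (as 6‑oxo‑5α‑steroids give 6β‑ols), which gives the (4S) alcohol, the C4 epimer of the target.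

**Step 14**
Reactants: 24 4-hydroxybenzoic acid
Product: 26 4-(tert-butyldimethylsilyloxy)benzoic acid, via bis-silyl derivative 25 (not isolated)
Conditions: TBSCl (2.2 equiv), imidazole, DMF, rt; then AcOH/THF/H2O, rt
Reagents that add atoms: tert-butylchlorodimethylsilane, CC(C)(C)[Si](C)(C)Cl
Why: Bis‑silylation followed by selective hydrolysis of the labile silyl ester should leave the aryl silyl ether.

**Step 15**
Reactants: 23 (1R,3R,3aR,4S,7R,8aS)-3,4-dihydroxy-3-isopropyl-6,8a-dimethyl-7-(triethylsilyloxy)-1,2,3,3a,4,7,8,8a-octahydroazulen-1-yl acetate; 26 4-(tert-butyldimethylsilyloxy)benzoic acid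
Product: 27 (1R,3R,3aR,4R,7R,8aS)-1-acetoxy-3-hydroxy-3-isopropyl-6,8a-dimethyl-7-(triethylsilyloxy)-1,2,3,3a,4,7,8,8a-octahydroazulen-4-yl 4-(tert-butyldimethylsilyloxy)benzoate
Conditions: PPh3, DIAD, toluene, 0 °C to rt
Reagents that add atoms: none
Why: Mitsunobu esterification: the carboxylate displaces the allylic oxyphosphonium by SN2 from the open face syn to C3a–H, so inversion sets (4R).

**Step 16**
Reactants: 27 (1R,3R,3aR,4R,7R,8aS)-1-acetoxy-3-hydroxy-3-isopropyl-6,8a-dimethyl-7-(triethylsilyloxy)-1,2,3,3a,4,7,8,8a-octahydroazulen-4-yl 4-(tert-butyldimethylsilyloxy)benzoate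
Product: 28 (1R,3R,3aR,4R,7R,8aS)-1-acetoxy-3,7-dihydroxy-3-isopropyl-6,8a-dimethyl-1,2,3,3a,4,7,8,8a-octahydroazulen-4-yl 4-hydroxybenzoate
Conditions: HF·pyridine, THF/pyridine, 0 °C to rt
Reagents that add atoms: none
Why: Fluoride cleaves both Si–O bonds while the acetate and the benzoate ester stay intact.

**Step 17**
Reactants: 28 (1R,3R,3aR,4R,7R,8aS)-1-acetoxy-3,7-dihydroxy-3-isopropyl-6,8a-dimethyl-1,2,3,3a,4,7,8,8a-octahydroazulen-4-yl 4-hydroxybenzoate
Product: 29 (1R,3R,3aR,4R,8aS)-1-acetoxy-3-hydroxy-3-isopropyl-6,8a-dimethyl-7-oxo-1,2,3,3a,4,7,8,8a-octahydroazulen-4-yl 4-hydroxybenzoate (CNP0087181.5)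
Conditions: MnO2 (activated, excess), CH2Cl2, rt
Reagents that add atoms: none
Why: MnO2 oxidation should be selective for the allylic C7 alcohol over the tertiary alcohol and the electron‑poor phenol.

**Compound list**
1 | (R)-2-hydroxy-3-methylbutanoic acid | CC(C)[C@@H](O)C(O)=O | starting material
2 | pivalaldehyde | CC(C)(C)C=O | starting material
3 | (2R,5R)-2-tert-butyl-5-isopropyl-1,3-dioxolan-4-one | CC(C)[C@H]1O[C@@H](C(C)(C)C)OC1=O | intermediate
4 | prenyl bromide (1-bromo-3-methylbut-2-ene) | CC(C)=CCBr | starting material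
5 | lithium enolate of 3 | CC(C)C1=C(O[Li])O[C@H](C(C)(C)C)O1 | intermediate (not isolated)
6 | (2R,5R)-2-tert-butyl-5-isopropyl-5-(3-methylbut-2-en-1-yl)-1,3-dioxolan-4-one | CC(C)[C@@]1(CC=C(C)C)O[C@@H](C(C)(C)C)OC1=O | intermediate
7 | (2R,5R)-2-tert-butyl-5-{[(2R)-3,3-dimethyloxiran-2-yl]methyl}-5-isopropyl-1,3-dioxolan-4-one | CC(C)[C@@]1(C[C@H]2OC2(C)C)O[C@@H](C(C)(C)C)OC1=O | intermediate
8 | (2R,5R)-2-tert-butyl-5-[(2R)-2-hydroxy-3-methylbut-3-en-1-yl]-5-isopropyl-1,3-dioxolan-4-one | CC(C)[C@@]1(C[C@@H](O)C(C)=C)O[C@@H](C(C)(C)C)OC1=O | intermediate (not isolated)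
9 | (3R,5R)-3-hydroxy-3-isopropyl-5-(prop-1-en-2-yl)dihydrofuran-2(3H)-one | CC(C)[C@]1(O)C[C@H](C(C)=C)OC1=O | intermediate
10 | (3R,5R)-3-isopropyl-5-(prop-1-en-2-yl)tetrahydrofuran-2,3-diol, anomer mixture | CC(C)[C@]1(O)C[C@H](C(C)=C)OC1O | intermediate
11 | 3-methylfuran | Cc1ccoc1 | starting material
12 | 4-methyl-2-furyllithium | [Li]c1cc(C)co1 | intermediate (not isolated)
13 | (2R,4R)-2-isopropyl-5-methyl-1-(4-methylfuran-2-yl)hex-5-ene-1,2,4-triol, both C1 epimers | CC(C)[C@](O)(C[C@@H](O)C(C)=C)C(O)c1cc(C)co1 | intermediate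
14 | 2-[(3R,5R)-3,5-dihydroxy-2,6-dimethylhept-6-en-3-yl]-6-hydroxy-5-methyl-2H-pyran-3(6H)-one | CC(C)[C@](O)(C[C@@H](O)C(C)=C)C1OC(O)C(C)=CC1=O | intermediate
15 | 6-hydroxy-2-[(4R,6R)-4-isopropyl-2-phenyl-6-(prop-1-en-2-yl)-1,3,2-dioxaborinan-4-yl]-5-methyl-2H-pyran-3(6H)-one | CC(C)[C@]1(C[C@H](C(C)=C)OB(c2ccccc2)O1)C1OC(O)C(C)=CC1=O | intermediate (not isolated)
16 | 6-acetoxy-2-[(4R,6R)-4-isopropyl-2-phenyl-6-(prop-1-en-2-yl)-1,3,2-dioxaborinan-4-yl]-5-methyl-2H-pyran-3(6H)-one | CC(C)[C@]1(C[C@H](C(C)=C)OB(c2ccccc2)O1)C1OC(OC(C)=O)C(C)=CC1=O | intermediate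
17 | 2-[(4R,6R)-4-isopropyl-2-phenyl-6-(prop-1-en-2-yl)-1,3,2-dioxaborinan-4-yl]-5-methylpyrylium-3-olate | CC(C)[C@]1(C[C@H](C(C)=C)OB(c2ccccc2)O1)c1[o+]cc(C)cc1[O-] | intermediate (not isolated)
18 | 1,3-O-phenylboranediyl derivative of 19 (oxygen bridge syn to both boronate oxygens, angular methyl anti) | c1ccccc1B2O[C@@H]3C[C@@](O2)(C(C)C)[C@]45O[C@@H](C(C)=CC5=O)C[C@]34C | intermediate (not isolated)
19 | (1R,3R,3aR,7R,8aR)-1,3-dihydroxy-3-isopropyl-6,8a-dimethyl-1,2,3,7,8,8a-hexahydro-4H-3a,7-epoxyazulen-4-one | O[C@@H]1C[C@@](O)(C(C)C)[C@]23O[C@@H](C(C)=CC3=O)C[C@]12C | intermediate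
20 | (1R,3R,3aR,7R,8aR)-3-hydroxy-3-isopropyl-6,8a-dimethyl-4-oxo-1,2,3,7,8,8a-hexahydro-4H-3a,7-epoxyazulen-1-yl acetate | CC(=O)O[C@@H]1C[C@@](O)(C(C)C)[C@]23O[C@@H](C(C)=CC3=O)C[C@]12C | intermediate
21 | (1R,3R,3aS,7R,8aS)-3,7-dihydroxy-3-isopropyl-6,8a-dimethyl-4-oxo-1,2,3,3a,4,7,8,8a-octahydroazulen-1-yl acetate | CC(=O)O[C@@H]1C[C@@](O)(C(C)C)[C@H]2C(=O)C=C(C)[C@H](O)C[C@]12C | intermediate
22 | (1R,3R,3aS,7R,8aS)-3-hydroxy-3-isopropyl-6,8a-dimethyl-4-oxo-7-(triethylsilyloxy)-1,2,3,3a,4,7,8,8a-octahydroazulen-1-yl acetate | CC(=O)O[C@@H]1C[C@@](O)(C(C)C)[C@H]2C(=O)C=C(C)[C@H](O[Si](CC)(CC)CC)C[C@]12C | intermediate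
23 | (1R,3R,3aR,4S,7R,8aS)-3,4-dihydroxy-3-isopropyl-6,8a-dimethyl-7-(triethylsilyloxy)-1,2,3,3a,4,7,8,8a-octahydroazulen-1-yl acetate | CC(=O)O[C@@H]1C[C@@](O)(C(C)C)[C@H]2[C@@H](O)C=C(C)[C@H](O[Si](CC)(CC)CC)C[C@]12C | intermediate
24 | 4-hydroxybenzoic acid | OC(=O)c1ccc(O)cc1 | starting material
25 | tert-butyldimethylsilyl 4-(tert-butyldimethylsilyloxy)benzoate | CC(C)(C)[Si](C)(C)OC(=O)c1ccc(O[Si](C)(C)C(C)(C)C)cc1 | intermediate (not isolated)
26 | 4-(tert-butyldimethylsilyloxy)benzoic acid | CC(C)(C)[Si](C)(C)Oc1ccc(cc1)C(O)=O | intermediate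
27 | (1R,3R,3aR,4R,7R,8aS)-1-acetoxy-3-hydroxy-3-isopropyl-6,8a-dimethyl-7-(triethylsilyloxy)-1,2,3,3a,4,7,8,8a-octahydroazulen-4-yl 4-(tert-butyldimethylsilyloxy)benzoate | CC(=O)O[C@@H]1C[C@@](O)(C(C)C)[C@H]2[C@H](OC(=O)c3ccc(O[Si](C)(C)C(C)(C)C)cc3)C=C(C)[C@H](O[Si](CC)(CC)CC)C[C@]12C | intermediate
28 | (1R,3R,3aR,4R,7R,8aS)-1-acetoxy-3,7-dihydroxy-3-isopropyl-6,8a-dimethyl-1,2,3,3a,4,7,8,8a-octahydroazulen-4-yl 4-hydroxybenzoate | CC(=O)O[C@@H]1C[C@@](O)(C(C)C)[C@H]2[C@H](OC(=O)c3ccc(O)cc3)C=C(C)[C@H](O)C[C@]12C | intermediate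
29 | (1R,3R,3aR,4R,8aS)-1-acetoxy-3-hydroxy-3-isopropyl-6,8a-dimethyl-7-oxo-1,2,3,3a,4,7,8,8a-octahydroazulen-4-yl 4-hydroxybenzoate | CC(=O)O[C@@H]1C[C@@](O)(C(C)C)[C@H]2[C@H](OC(=O)c3ccc(O)cc3)C=C(C)C(=O)C[C@]12C | target

**Step count**
Total: 17 steps. Longest linear sequence: 16 steps (1–13 and 15–17); step 14 is a one‑step side branch.

**Steps most likely to fail**

Step 9. The congested cycloaddition, which joins the fully substituted C3a to the quaternary C8a, may be outrun by ylide dimerisation or by β‑elimination of the C3 oxygen. Facial control would also be lost if the boronate opens under the basic conditions.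

Step 11. Vinylogous scission of the C7–O bond or conjugate reduction of the enone may compete with cleavage of the C3a–O bond, and the enolate may be protonated on the wrong face. The fallback takes the alkene out of play first. It sets out from 20, which is hydrogenated from the face of the oxygen bridge (H2, Pd/C, EtOAc) to the dihydro ketone F1. SmI2/MeOH cleavage of this plain α‑alkoxy ketone should give the ring‑opened hydroxy ketone F2, which is silylated (TESCl, imidazole) to its triethylsilyl ether F3. IBX dehydrogenation (DMSO/toluene, 70 °C) can only introduce the C5=C6 bond, because C3 and C8a carry no hydrogen, and it rejoins the route at 22.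

Step 15. Elimination to the diene, SN2′ attack at C6 or incomplete inversion may occur at the hindered allylic carbinol. The same fallback applies if the hydride in step 13 takes the other face. It separates inversion from acylation and sets out from 23. Mitsunobu reaction with the more acidic 4‑nitrobenzoic acid (PPh3, DIAD) should give the inverted 4‑nitrobenzoate F4. Selective methanolysis (NaN3, MeOH, 40 °C), which spares the C1 acetate, should give the (4R)‑alcohol F5. Acylation with 26 (EDC, DMAP, CH2Cl2) proceeds with retention and rejoins the route at 27. F5 is also the compound a reversed facial course in step 13 would deliver directly.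

**Further compounds**
F1 | step 11 | 5,6-dihydro derivative of 20 (6-methyl anti to the oxygen bridge) | CC(=O)O[C@@H]1C[C@@](O)(C(C)C)[C@]23O[C@@H]([C@H](C)CC3=O)C[C@]12C
F2 | step 11 | 5,6-dihydro derivative of 21 | CC(=O)O[C@@H]1C[C@@](O)(C(C)C)[C@H]2C(=O)C[C@@H](C)[C@H](O)C[C@]12C
F3 | step 11 | 7-O-triethylsilyl ether of F2 | CC(=O)O[C@@H]1C[C@@](O)(C(C)C)[C@H]2C(=O)C[C@@H](C)[C@H](O[Si](CC)(CC)CC)C[C@]12C
F4 | step 15 | (4R)-4-nitrobenzoate from 23 with inversion at C4 | CC(=O)O[C@@H]1C[C@@](O)(C(C)C)[C@H]2[C@H](OC(=O)c3ccc(cc3)[N+](=O)[O-])C=C(C)[C@H](O[Si](CC)(CC)CC)C[C@]12C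
F5 | step 15 | (4R)-alcohol, the C4 epimer of 23 | CC(=O)O[C@@H]1C[C@@](O)(C(C)C)[C@H]2[C@H](O)C=C(C)[C@H](O[Si](CC)(CC)CC)C[C@]12C
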